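## Retrosynthetic overview

1. Feature: in the single carbocycle (ring A) the tertiary carbinol C1, which carries the C7H2OBz branch, lies para to the oxygenated C4. C2=C3 lies on one side and the C5,C6-diol on the other, so ring A is a dearomatised 4-hydroxybenzyl benzoate whose C5=C6 and C2=C3 alkenes are enantiotopic.
2. Late disconnections: the O4 benzoate and C4–H go back to a C4 ketone (axial hydride on a conformationally pinned enone). The C6–O bond (trans to C5–O, cis to C7) goes back to a C5,C6-oxirane cis to the C1 hydroxyl, opened at C6 with inversion by the C7 benzoate.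
3. Key disconnection: the oxirane (C5–O and C6–O) goes back to the achiral para-quinol by a catalytic desymmetrising nucleophilic epoxidation that fixes C1, C5 and C6 in one operation.
4. Ring order: ring A is bought as the arene. The oxirane forms in step 3, a transient 1,3-dioxan-2-ylium ring in step 4, and a seven-membered disiloxane protecting ring in step 5 (removed in step 8).

Key step: step 3

Convention: C1 is the carbinol carbon bearing C7H2, followed by C2=C3, C4, C5 and C6. The upper face is the face of the C1 hydroxyl, and all descriptors use this numbering. The target is (1R,4S,5S,6S), with O1 up, C7 down, O6 down, O5 up and O4 down.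

Assumption: the sense of induction of the cinchona amine on a quinol cannot be read off from simple cyclohexenones. 9-Amino-9-deoxy-epi-quinine is written for the (1R,5S,6R) series, and the pseudo-enantiomeric 9-amino-9-deoxy-epi-quinidine takes its place if a first trial shows the antipode.

## Route

Step 1
Reactants: 1 4-hydroxybenzyl alcohol; 2 benzoic acid
Product: 3 4-hydroxybenzyl benzoate
Conditions: PPh3, DIAD, THF, 0 °C to rt
Reagents that add atoms: benzoic acid (2), O=C(O)c1ccccc1
Why: Mitsunobu esterification, in which only the alcohol is activated as an oxyphosphonium ion and the carboxylic acid, far more acidic than the phenol, is the partner that is deprotonated and alkylated, so O7 is acylated with the phenol left free and no stereocentre is formed.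

Step 2
Reactants: 3 4-hydroxybenzyl benzoate
Product: 4 (1-hydroxy-4-oxocyclohexa-2,5-dien-1-yl)methyl benzoate (achiral para-quinol)
Conditions: PhI(OAc)2, MeCN/H2O (3:1), 0 °C
Reagents that add atoms: water, O
Why: Oxidative dearomatisation of a para-substituted phenol with a hypervalent iodine reagent, in which the aryloxyiodane loses PhI while water adds to the substituted para carbon C1; because O7 is already acylated the quinol cannot shed C7 as formaldehyde by retro-aldol-type cleavage, which is why esterification precedes oxidation, and 4 keeps a mirror plane through C1 and C4.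

Step 3
Reactants: 4 (1-hydroxy-4-oxocyclohexa-2,5-dien-1-yl)methyl benzoate
Product: 5 [(1R,5S,6R)-5,6-epoxy-1-hydroxy-4-oxocyclohex-2-en-1-yl]methyl benzoate (oxirane on the upper face, cis to the C1 hydroxyl)
Conditions: 9-amino-9-deoxy-epi-quinine (10 mol %), CF3CO2H (20 mol %), 30% aq. H2O2 (1.1 equiv), 1,4-dioxane, 30 °C
Reagents that add atoms: hydrogen peroxide, OO
Why: The primary amine condenses with the C4 ketone to an unsaturated iminium ion, H2O2 held by the protonated quinuclidine adds to C6, and the resulting peroxy-dienamine attacks the proximal peroxide oxygen through C5 with loss of water, after which hydrolysis releases 5 and the amine (asymmetric Weitz–Scheffer epoxidation under iminium catalysis). The closest known reactions are the cinchona-primary-amine/H2O2 epoxidation of cyclic enones and the catalytic asymmetric nucleophilic epoxidation of achiral cyclohexa-2,5-dienones such as quinone monoketals. The oxirane closes by a 3-exo-tet displacement on the O–O bond, and the ring forces C5–O and C6–O to be cis. The absolute configuration at C5 and C6 comes from the catalyst, which accepts only one prochiral face of a β-carbon, while C1 becomes stereogenic in the same event and its relation to the oxirane (hydroxyl cis) comes from attack on the hydroxyl face, the face para-quinols prefer in peroxide epoxidations because the C1 hydroxyl hydrogen-bonds to the incoming peroxide. Two selections are therefore needed: of the two attacks that fit the catalyst (C6 from the upper face, C2 from the lower face) the hydroxyl picks the first, so a lapse in face selectivity should show up as a separable anti diastereomer and not as the enantiomer. Mono-epoxidation is secured by keeping H2O2 near one equivalent, and a slight overrun should raise enantiomeric purity because the minor enantiomer still holds the alkene the catalyst prefers and is drained to the achiral bis-epoxide.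

Step 4
Reactants: 5 [(1R,5S,6R)-5,6-epoxy-1-hydroxy-4-oxocyclohex-2-en-1-yl]methyl benzoate
Product: 7 [(1R,5S,6S)-1,5,6-trihydroxy-4-oxocyclohex-2-en-1-yl]methyl benzoate, via acyloxonium trifluoroborate zwitterion 6 (not isolated)
Conditions: BF3·OEt2 (2 equiv), CH2Cl2, −40 to 0 °C; then H2O/THF, 0 °C
Reagents that add atoms: water, O
Why: Lewis-acid epoxide opening with neighbouring-group participation of an ester, in which the carbonyl oxygen of the C7 benzoate, held on the lower face, can reach only C6 and displaces the activated oxirane oxygen from behind (6-exo-tet, trans-diaxial opening, with the C4 ketone disfavouring charge build-up at C5), so C6 is inverted to S and the C5–O bond is untouched; water then converts 6 through its hemi-orthoester into the hydroxy ester, whose acyl group rests on primary O7 as the least hindered position.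

Step 5
Reactants: 7 [(1R,5S,6S)-1,5,6-trihydroxy-4-oxocyclohex-2-en-1-yl]methyl benzoate
Product: 8 5,6-O-(1,1,3,3-tetraisopropyldisiloxane-1,3-diyl) derivative of 7, (1R,5S,6S), C1 hydroxyl free
Conditions: TIPDSCl2 (1.1 equiv), pyridine, 0 °C to rt
Reagents that add atoms: 1,3-dichloro-1,1,3,3-tetraisopropyldisiloxane, CC(C)[Si](Cl)(C(C)C)O[Si](Cl)(C(C)C)C(C)C
Why: Cyclic disiloxane protection of a vicinal diol, in which the two secondary hydroxyls are silylated in turn to close a seven-membered ring while the tertiary C1 hydroxyl is too hindered to react; since the bridge can only span gauche oxygens it pins the trans-diol diequatorial, which two separate bulky silyl ethers (prone to go diaxial) would not.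

Step 6
Reactants: 8 5,6-O-TIPDS enone
Product: 9 (1R,4S,5R,6S)-allylic alcohol: [4-hydroxy-1-hydroxy-5,6-O-(tetraisopropyldisiloxane-1,3-diyl)dioxycyclohex-2-en-1-yl]methyl benzoate, C4 hydroxyl on the lower face, trans to O5
Conditions: NaBH4, CeCl3·7H2O, MeOH/CH2Cl2 (1:1), −78 °C
Reagents that add atoms: none
Why: Luche reduction (1,2-selective), in which hydride adds to C4 of the half-chair fixed by the disiloxane bridge along the axial trajectory from the upper face, where only the axial H6 stands, giving the pseudo-equatorial 4S alcohol trans to O5, the usual course for cyclohexenones that carry an equatorial alkoxy group on the saturated α-carbon.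

Step 7
Reactants: 9 (1R,4S,5R,6S)-allylic alcohol; 10 benzoyl chloride
Product: 11 (1R,4S,5R,6S)-4-O-benzoate of 9 (dibenzoate, O5/O6 bridged by TIPDS, C1 hydroxyl free)
Conditions: BzCl (1.3 equiv), pyridine, DMAP (cat.), CH2Cl2, 0 °C to rt
Reagents that add atoms: benzoyl chloride (10), O=C(Cl)c1ccccc1
Why: Nucleophile-catalysed acylation (pyridine/DMAP) of the only secondary hydroxyl, in which the tertiary C1 hydroxyl does not react at this temperature and C4 keeps its configuration because its C–O bond is not touched.

Step 8
Reactants: 11 TIPDS-protected dibenzoate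
Product: 12 kweichowenol B, [(1R,4S,5S,6S)-4-(benzoyloxy)-1,5,6-trihydroxycyclohex-2-en-1-yl]methyl benzoate
Conditions: HF·pyridine, THF, 0 °C to rt
Reagents that add atoms: none
Why: Fluoride-driven Si–O cleavage under weakly acidic conditions removes the disiloxane bridge without base, so neither benzoate should migrate to the freed O5 or O6 hydroxyl and no stereocentre is affected.

## Compound list

1 | 4-hydroxybenzyl alcohol | OCc1ccc(O)cc1 | starting material
2 | benzoic acid | O=C(O)c1ccccc1 | starting material
3 | 4-hydroxybenzyl benzoate | O=C(OCc1ccc(O)cc1)c1ccccc1 | intermediate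
4 | (1-hydroxy-4-oxocyclohexa-2,5-dien-1-yl)methyl benzoate, achiral para-quinol | O=C(OCC1(O)C=CC(=O)C=C1)c1ccccc1 | intermediate
5 | [(1R,5S,6R)-5,6-epoxy-1-hydroxy-4-oxocyclohex-2-en-1-yl]methyl benzoate, oxirane cis to the C1 hydroxyl | O=C(OC[C@]1(O)C=CC(=O)[C@H]2O[C@@H]12)c1ccccc1 | intermediate
6 | cis-fused 2-phenyl-1,3-dioxan-2-ylium ion spanning O7 and O6 (C6 inverted, O6 on the lower face), O5 bound to BF3, zwitterion | O[C@@]12C=CC(=O)[C@@H](O[B-](F)(F)F)[C@@H]1[O+]=C(c1ccccc1)OC2 | intermediate
7 | [(1R,5S,6S)-1,5,6-trihydroxy-4-oxocyclohex-2-en-1-yl]methyl benzoate | O=C(OC[C@]1(O)C=CC(=O)[C@@H](O)[C@@H]1O)c1ccccc1 | intermediate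
8 | 5,6-O-(1,1,3,3-tetraisopropyldisiloxane-1,3-diyl) derivative of 7, (1R,5S,6S) | O=C(OC[C@]1(O)C=CC(=O)[C@H]2O[Si](C(C)C)(C(C)C)O[Si](C(C)C)(C(C)C)O[C@H]12)c1ccccc1 | intermediate
9 | (1R,4S,5R,6S)-allylic alcohol from 8, C4 hydroxyl trans to O5 | O=C(OC[C@]1(O)C=C[C@H](O)[C@H]2O[Si](C(C)C)(C(C)C)O[Si](C(C)C)(C(C)C)O[C@H]12)c1ccccc1 | intermediate
10 | benzoyl chloride | O=C(Cl)c1ccccc1 | starting material
11 | (1R,4S,5R,6S)-4-O-benzoate of 9 | O=C(OC[C@]1(O)C=C[C@H](OC(=O)c2ccccc2)[C@H]3O[Si](C(C)C)(C(C)C)O[Si](C(C)C)(C(C)C)O[C@H]13)c1ccccc1 | intermediate
12 | kweichowenol B, [(1R,4S,5S,6S)-4-(benzoyloxy)-1,5,6-trihydroxycyclohex-2-en-1-yl]methyl benzoate | O=C(OC[C@]1(O)C=C[C@H](OC(=O)c2ccccc2)[C@@H](O)[C@@H]1O)c1ccccc1 | target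

Total step count: 8. Longest linear sequence: 8 steps (from 1).

## Steps most likely to fail

**1. Step 3.**
- What may go wrong:
  - sluggish iminium formation on the cross-conjugated ketone;
  - attack on the face away from the hydroxyl;
  - weak discrimination between the enantiotopic alkenes;
  - acid-induced dienone–phenol rearrangement of the quinol.
- Fallback: it sets out from benzoyl chloride 10, with purchased 4,4-dimethoxycyclohexa-2,5-dienone F1 as the ring source, and comes back at 5. The two selections are taken apart.
- In F1 the two alkenes are equivalent and each has enantiotopic faces, so a phase-transfer Weitz–Scheffer epoxidation needs only one choice. N-Benzylcinchonidinium chloride or its cinchoninium pseudo-enantiomer, t-BuOOH, aq. NaOH and toluene should give (1R,6S)-5,5-dimethoxy-7-oxabicyclo[4.1.0]hept-3-en-2-one F2, to be enriched by crystallisation if required.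
- (i-PrO)Me2SiCH2MgCl with CeCl3 in THF at −78 °C should add 1,2 to the ketone anti to the oxirane. This gives the silylmethyl carbinol F3, with the new hydroxyl cis to the oxirane.
- Tamao oxidation (H2O2, KF, KHCO3, THF/MeOH) gives the epoxy diol ketal F4.
- Benzoyl chloride 10 in pyridine/CH2Cl2 at 0 °C acylates the primary hydroxyl to give the benzoate ketal F5.
- Pyridinium p-toluenesulfonate in aqueous acetone unmasks the C4 ketone to give 5.

**2. Step 4.**
- What may go wrong:
  - a 1,2-acyl shift of the epoxy ketone with ring contraction;
  - enolisation toward C5 followed by β-elimination of O6 and aromatisation;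
  - drift of the benzoyl group from O7 to O6.
- Fallback: it sets out from 5 and comes back at 7. The ketone is taken out of play while the oxirane is opened.
- Luche reduction of 5 (NaBH4, CeCl3·7H2O, MeOH, −78 °C) gives the epoxy diol F6. Hydride is expected anti to the oxirane, but the configuration at C4 is of no consequence.
- BF3·OEt2 in CH2Cl2 at −78 °C lets the C7 benzoate open this more basic, non-enolisable oxirane at C6, giving the acyloxonium zwitterion F7. Water turns it into the tetraol monobenzoate F8.
- MnO2 in CH2Cl2 oxidises only the allylic C4 hydroxyl back to the enone 7.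

**3. Step 6.**
- What may go wrong: poor facial selectivity if the pseudo-axial C7 branch distorts the half-chair, or some 1,4-reduction.
- Fallback: it sets out from 8 and comes back at 11. The sequence is made stereoconvergent by inversion in place of retention.
- The C4-epimeric alcohol F9 (hydroxyl cis to O5), separated from 9 after the reduction, is esterified with benzoic acid 2 under Mitsunobu conditions (PPh3, DIAD, toluene, 0 °C to rt). This places the benzoate on the lower face by SN2 inversion at C4 and gives 11 directly.
- Any 9 formed goes through step 7 as planned.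

## Further compounds

F1 | step 3 | 4,4-dimethoxycyclohexa-2,5-dienone (purchased) | COC1(OC)C=CC(=O)C=C1
F2 | step 3 | (1R,6S)-5,5-dimethoxy-7-oxabicyclo[4.1.0]hept-3-en-2-one | O=C1C=CC(OC)(OC)[C@H]2O[C@@H]12
F3 | step 3 | 1,2-adduct of F2: tertiary carbinol bearing CH2SiMe2(O-i-Pr), hydroxyl cis to the oxirane | CC(C)O[Si](C)(C)C[C@]1(O)C=CC(OC)(OC)[C@H]2O[C@@H]12
F4 | step 3 | epoxy diol ketal (C7 hydroxymethyl, C1 hydroxyl cis to the oxirane) | OC[C@]1(O)C=CC(OC)(OC)[C@H]2O[C@@H]12
F5 | step 3 | C7 benzoate of F4 (dimethyl ketal of 5) | O=C(OC[C@]1(O)C=CC(OC)(OC)[C@H]2O[C@@H]12)c1ccccc1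
F6 | step 4 | epoxy diol from 5, C4 hydroxyl cis to the oxirane | O=C(OC[C@]1(O)C=C[C@@H](O)[C@H]2O[C@@H]12)c1ccccc1
F7 | step 4 | 2-phenyl-1,3-dioxan-2-ylium trifluoroborate zwitterion from F6 (C6 inverted) | O[C@@]12C=C[C@@H](O)[C@@H](O[B-](F)(F)F)[C@@H]1[O+]=C(c1ccccc1)OC2
F8 | step 4 | tetraol monobenzoate, O1, O4 and O5 on the upper face, O6 on the lower face | O=C(OC[C@]1(O)C=C[C@@H](O)[C@@H](O)[C@@H]1O)c1ccccc1
F9 | step 6 | C4 epimer of 9, hydroxyl cis to O5 | O=C(OC[C@]1(O)C=C[C@@H](O)[C@H]2O[Si](C(C)C)(C(C)C)O[Si](C(C)C)(C(C)C)O[C@H]12)c1ccccc1
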